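Blue is a near twin of the flask: both hold 0.500 M partner on about 1.0 M substrate, but blue carries 0.42 M protic impurity, more than the 0.300 M of the flask.

| flask | substrate | partner | protic impurity | remark | time |
|---|---|---|---|---|---|
| blue | 1 M | 0.50 M | 0.42 M | run made earlier |  |
| amber | 1 M | 0.50 M | 0.66 M | run made earlier |  |
| red | 2 M | 0.50 M | 0.30 M | run made earlier |  |
| flask | 1.0 M | 0.500 M | 0.300 M |  | 3.0 h |

| run | time / h | target / % | substrate / % |
|---|---|---|---|
| blue | 0.200 | 2 | 76 |
| blue | 0.417 | 16 | 64 |
| blue | 0.833 | 18 | 49 |
| blue | 1.50 | 15 | 36 |
| blue | 3.00 | 2 | 29 |
| amber | 0.200 | 6 | 76 |
| amber | 0.417 | 14 | 65 |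
| amber | 0.833 | 14 | 55 |
| amber | 1.50 | 8 | 44 |
| amber | 3.00 | 2 | 35 |
| red | 0.200 | 6 | 80 |
| red | 0.417 | 7 | 71 |
| red | 0.833 | 4 | 63 |
| red | 1.50 | 4 | 55 |
| red | 3.00 | 0 | 56 |

(scatter of a reading: 1.5 percentage points)

1. time up to 3.0 h at which target stands highest
2. the amount of target, in percent of the substrate charged, at that time
3. earliest time at which at least nineteen twentieths of that best amount are there
4. latest time at which they still are

- in percentages every species weighs as the substrate in it: one side product counts as two
- steps thought possible: intermediate -> target; substrate + target -> side product; partner + protic impurity -> quenched reagent; substrate + partner -> intermediate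

Partner can go two ways. With substrate it gives intermediate, which becomes target, and target then takes a second substrate to side product; with impurity it gives quenched reagent. Both rates carry partner, so dividing one by the other removes partner and time. Partner sent to intermediate per partner quenched equals substrate over impurity, times a constant: the split factor, or selectivity factor.

If the last reading is taken as the end of the run, partner that went the useful way is counted as half of substrate lost plus target standing. In blue that is 0.365 M, and the remainder, 0.135 M, is counted as quenched. Amber gives 0.165 M quenched and red 0.0600 M. Taking midpoint substrate and impurity, the factor reads 1.48 in blue, 1.74 in amber and 1.27 in red, so roughly 1.49; the forecast's ratio is 1.7.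

This reckoning, mine and not the forecast's, starts the flask at 4.97 partners to intermediate per partner quenched, and blue at 3.56. With the last substrate reading and the quenched amount of blue borrowed for the midpoints, it gives the flask 0.0972 M quenched, less than blue. So substrate should finally fall to 19.4% in the flask, against 27.0% in blue.

The factor holds no time, so the peak comes from the forecast: 18% at 1 h, with the window asked for running from 0.72 h to 1.3 h, on the ground that “the flask has less impurity than blue, so I expect about 18%”.

The flask peaks at 0.789 h with 18.4%, and its window asked for runs from 0.594 h to 1.04 h.

intermediate → target (k = 0.00100 /s); substrate + target → side product (k = 6.80 × 10⁻⁴ /M/s); partner + protic impurity → quenched reagent (k = 7.00 × 10⁻⁴ /M/s); substrate + partner → intermediate (k = 0.00110 /M/s) The forecast's 18% holds, while its 1 h lies later. At 3.00 h the flask holds 0.0911 M quenched reagent, against 0.0972 M reckoned. A neighbour charged with 0.60 M substrate starts at 2.98 partners to intermediate per partner quenched. With its 11.3% of substrate left, the factor gives 0.159 M quenched, and that neighbour holds 0.143 M at 3.00 h.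

(The earlier runs and the new flask were computed with made-up constants; the scatter is artificial.)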